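A small charge of substrate, 0.10 M, faces 0.110 M of reagent in this flask, while the theta run held 0.15 M of substrate and 0.11 M of reagent and was followed by its side product A and target, not by its reagent.

| flask | substrate | reagent | remark | time |
|---|---|---|---|---|
| theta | 0.15 M | 0.11 M | run made earlier |  |
| flask | 0.10 M | 0.110 M |  | 3.0 h |

theta run (percent of the substrate charged)

| time / min | side product A / % | target / % |
|---|---|---|
| 4.00 | 0 | 0 |
| 8.00 | 2.4 | 0.9 |
| 15.0 | 3.1 | 3.6 |
| 30.0 | 1.8 | 10.0 |
| 50.0 | 4.0 | 14.6 |

(each reading ± 1 percentage point)

- what was read earlier has a scatter of 1 percentage point, one standard deviation

- share of side product A in side product A plus target at 6.0 min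
- share of side product A in side product A plus target at 30 min
- share of side product A in side product A plus target at 3.0 h
- which of side product A and target there is more of at 3.0 h

In fractions of the charge, the quantity to carry is the reagent charged per substrate charged, the equivalents ratio 1.10, against 0.733 in the theta run. The rule is this: if each substrate used costs more reagent than this ratio, reagent is the limiting reagent and substrate remains. The theta run reads no reagent, so the cost is open. My own reckoning assumes, without a reading behind it, a cost between one and two. At an assumed cost of one, reagent in this flask stands 10.0% of the substrate charge ahead, a margin that a cost above 1.10 removes. At an assumed cost of two, the reagent of this flask covers 55.0% of its substrate. This bracket concerns substrate used and gives no share.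

The forecast, “assuming first order in each reactant”, gives shares of 73%, 23% and 7% at the three times, with target ahead.

The flask gives 71.3%, 22.9% and 15.7%, with target ahead at 26.1% against 4.84% of side product A.

    substrate + reagent ⇌ intermediate A (K = 22.0 L mol⁻¹, k = 0.00900 L mol⁻¹ s⁻¹)
    substrate + reagent → side product A (k = 5.50 × 10⁻⁴ L mol⁻¹ s⁻¹)
    intermediate A → intermediate B (k = 8.30 × 10⁻⁴ s⁻¹)
    reagent + intermediate A → intermediate C (k = 0.0170 L mol⁻¹ s⁻¹)
    intermediate C → target (k = 8.50 × 10⁻⁴ s⁻¹)
    reagent + intermediate B → side product B (k = 0.0120 L mol⁻¹ s⁻¹)

The first two shares agree with the forecast, and the last stands 8.7 percentage points above it. After 3.00 h the flask holds 33.4% of its substrate and 0.46% of its reagent, so reagent ended first. The ratio turns this into a cost in this flask, up to that time, of 1.65 reagent per substrate used, which is more than the ratio itself.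

The neighbour flask with 0.28 M of reagent has a ratio of 2.80, more than the assumed top cost of two, so there substrate should go first. Computed, that neighbour ends with 0.0164% of its substrate and 30.9% of its reagent, a cost in that flask of 1.94 reagent per substrate used.

The earlier runs and the new flask are calculated on assumed constants.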